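**Retrosynthetic overview**
- The target comes from a 9α-hydroxy-8-silyloxy-2-ketone by C9 senecioylation and C8 silyl-to-acetyl exchange; the 9α-carbinol comes from equatorial hydride delivery to the C9 ketone of a cis-fused 2,9-dione (a 1,4-diketone through C1–C10).
- Key disconnection C9–C10: an intramolecular Stetter reaction in which the C9 aldehyde reacts as an acyl anion (Breslow intermediate) with enone carbon C10; this closes ring B and fixes the cis ring fusion.
- C4/C5: copper-catalysed desymmetrising conjugate methylation of a 4,4-disubstituted cyclohexadienone.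
- C7/C8 and the isopropenyl group: enantioselective glyoxylate–ene reaction on a prenyl side chain.
- Ring order: ring A is the carbocycle of p-cresol (dearomatised with para-allylation in step 1); ring B is closed in step 7.

Assumption: atoms are numbered as in eremophilane (ring A = C1–C5 and C10, ketone at C2, methyl C15 on C4, methyl C14 on C5; ring B = C5–C10, isopropenyl C11–C13 on C7, acetate on C8, senecioate on C9), and the ligand enantiomers named in steps 3 and 5 follow the published sense of induction for simpler alkenes and enones (the mirror-image ligand would be used if this substrate responded oppositely).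

**Step 1**
Reactants: 1 p-cresol (4-methylphenol); 2 allyltrimethylsilane
Product: 3 4-methyl-4-(prop-2-en-1-yl)cyclohexa-2,5-dien-1-one
Conditions: PhI(OAc)2 (1.1 equiv), 2 (4 equiv), (CF3)2CHOH, −20 → 0 °C
Reagents that add atoms: none
Why: Hypervalent-iodine oxidation turns the phenol into a phenoxenium ion (an extended enolonium) that the allylsilane traps at the methyl-bearing para carbon (oxidative dearomatisation with Hosomi–Sakurai-type allylation), creating the future C5 quaternary carbon, which is still achiral.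

**Step 2**
Reactants: 3 4-methyl-4-(prop-2-en-1-yl)cyclohexa-2,5-dien-1-one; 4 2-methylbut-2-ene
Product: 5 4-methyl-4-(3-methylbut-2-en-1-yl)cyclohexa-2,5-dien-1-one
Conditions: second-generation Grubbs catalyst RuCl2(=CHPh)(PCy3)(H2IMes) (3 mol %), 4 (co-solvent), CH2Cl2, 23 °C
Reagents that add atoms: none
Why: Olefin cross-metathesis with excess 2-methylbut-2-ene converts the terminal allyl group into a prenyl group while the electron-poor, hindered dienone alkenes stay untouched; no stereocenter is formed.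

**Step 3**
Reactants: 5 4-methyl-4-(3-methylbut-2-en-1-yl)cyclohexa-2,5-dien-1-one; 6 ethyl glyoxylate
Product: 7 ethyl (2R,3R)-2-hydroxy-4-methyl-3-[(1-methyl-4-oxocyclohexa-2,5-dien-1-yl)methyl]pent-4-enoate
Conditions: [Cu((R,R)-t-Bu-box)](SbF6)2 (10 mol %; from CuCl2, 2,2'-(propane-2,2-diyl)bis[(4R)-4-tert-butyl-4,5-dihydrooxazole] and AgSbF6), 6 (3 equiv), CH2Cl2, 0 → 23 °C
Reagents that add atoms: none
Why: Catalytic enantioselective glyoxylate–ene reaction in which the less substituted prenyl carbon attacks the chelated glyoxylate with hydrogen transfer from a methyl group (this generates the isopropenyl group); the ligand fixes the aldehyde face (C8, R), and the exo-type envelope, with the fully substituted alkene carbon over the formyl hydrogen and the C6 substituent turned away from the chelate, is predicted to give the anti isomer (C7, R).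

**Step 4**
Reactants: 7 ethyl (2R,3R)-2-hydroxy-4-methyl-3-[(1-methyl-4-oxocyclohexa-2,5-dien-1-yl)methyl]pent-4-enoate
Product: 8 ethyl (2R,3R)-2-[(tert-butyldimethylsilyl)oxy]-4-methyl-3-[(1-methyl-4-oxocyclohexa-2,5-dien-1-yl)methyl]pent-4-enoate
Conditions: t-BuMe2SiCl, imidazole, DMF, 23 °C
Reagents that add atoms: tert-butyldimethylsilyl chloride CC(C)(C)[Si](C)(C)Cl
Why: Standard silylation of the secondary alcohol under non-acidic conditions that spare the rearrangement-prone dienone; the silyl ether survives hydride and carbene chemistry and both stereocenters are untouched.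

**Step 5**
Reactants: 8 ethyl (2R,3R)-2-[(tert-butyldimethylsilyl)oxy]-4-methyl-3-[(1-methyl-4-oxocyclohexa-2,5-dien-1-yl)methyl]pent-4-enoate
Product: 10 ethyl (2R,3R)-2-[(tert-butyldimethylsilyl)oxy]-3-{[(1S,6S)-1,6-dimethyl-4-[(trimethylsilyl)oxy]cyclohexa-2,4-dien-1-yl]methyl}-4-methylpent-4-enoate, via methylzinc dienolate 9 (not isolated)
Conditions: Cu(OTf)2 (2.5 mol %), phosphoramidite L1 [(R)-1,1'-binaphthalene-2,2'-diyl N,N-bis((S)-1-phenylethyl)phosphoramidite] (5 mol %), ZnMe2 (1.5 equiv), toluene, −20 °C; then Me3SiOTf, −20 → 0 °C; Et3N, pentane, filtration, used crude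
Reagents that add atoms: dimethylzinc C[Zn]C; trimethylsilyl triflate C[Si](C)(C)OS(=O)(=O)C(F)(F)F
Why: Copper–phosphoramidite-catalysed asymmetric conjugate addition of ZnMe2 desymmetrises the dienone: the ligand selects the enone face at C4 (S), methyl enters the flat ring anti to the bulky C6 side chain and therefore cis to the C5 methyl (this sets C5), and silylation of the zinc enolate keeps the ring carbonyl masked for the next step.

**Step 6**
Reactants: 10 ethyl (2R,3R)-2-[(tert-butyldimethylsilyl)oxy]-3-{[(1S,6S)-1,6-dimethyl-4-[(trimethylsilyl)oxy]cyclohexa-2,4-dien-1-yl]methyl}-4-methylpent-4-enoate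
Product: 12 (2R,3R)-2-[(tert-butyldimethylsilyl)oxy]-3-{[(1R,6S)-1,6-dimethyl-4-oxocyclohex-2-en-1-yl]methyl}-4-methylpent-4-enal, via silyl dienol ether aldehyde 11 (not isolated)
Conditions: i-Bu2AlH (1.2 equiv), CH2Cl2, −78 °C; then 1 M aq. HCl, THF, 0 °C
Reagents that add atoms: none
Why: Partial ester reduction stops at the aldehyde because the α-silyloxy ester forms a chelated aluminium hemiacetal at −78 °C while the ring carbonyl is inert as its silyl dienol ether; dilute acid then protonates C3 and releases the conjugated C1=C10 enone (enol ether hydrolysis) without touching a stereocenter.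

**Step 7**
Reactants: 12 (2R,3R)-2-[(tert-butyldimethylsilyl)oxy]-3-{[(1R,6S)-1,6-dimethyl-4-oxocyclohex-2-en-1-yl]methyl}-4-methylpent-4-enal
Product: 13 (4S,5R,7R,8R,10S)-8-[(tert-butyldimethylsilyl)oxy]eremophil-11-ene-2,9-dione (cis-fused, H-10 cis to C14)
Conditions: 2-(pentafluorophenyl)-6,7-dihydro-5H-pyrrolo[2,1-c][1,2,4]triazol-2-ium tetrafluoroborate (20 mol %), KN(SiMe3)2 (18 mol %), toluene, 23 → 40 °C
Reagents that add atoms: none
Why: Proposed new method: the triazolylidene adds to the aldehyde to give the Breslow intermediate, an acyl anion equivalent at C9, which attacks the normally electrophilic enone carbon C10 in a 6-exo Michael addition (intramolecular Stetter reaction; closest precedent is carbene-catalysed Stetter cyclisation of tethered aldehydes onto cyclohexadienones and cyclic enones next to a quaternary carbon), unveiling the C2/C9 1,4-diketone; the tether can only reach C10 on the face it occupies, through a chair with isopropenyl and silyloxy equatorial, so the decalin is cis-fused (C10, S).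

**Step 8**
Reactants: 13 (4S,5R,7R,8R,10S)-8-[(tert-butyldimethylsilyl)oxy]eremophil-11-ene-2,9-dione
Product: 16 (4S,5R,7R,8R,9S,10S)-8-[(tert-butyldimethylsilyl)oxy]-9-hydroxyeremophil-11-en-2-one, via C2 dimethyl ketal 14 (not isolated), via ketal alcohol 15 (not isolated)
Conditions: HC(OMe)3, MeOH, PPTS (cat.), 23 °C; concentrate; LiBH(s-Bu)3, THF, −78 °C; then 1 M aq. HCl, THF, 0 °C
Reagents that add atoms: trimethyl orthoformate COC(OC)OC (its methoxy groups are present only in 14 and 15)
Why: Temporary-protection chemoselective reduction: only the unhindered C2 ketone is ketalised (the α-silyloxy, α-branched C9 ketone is not), the bulky borohydride then attacks C9 equatorially from the convex β face because the α face is blocked by the axial C4 arm of ring A, giving the axial 9α-alcohol cis to O-8 (C9, S), and aqueous acid returns the C2 ketone.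

**Step 9**
Reactants: 16 (4S,5R,7R,8R,9S,10S)-8-[(tert-butyldimethylsilyl)oxy]-9-hydroxyeremophil-11-en-2-one; 17 3-methylbut-2-enoyl chloride (senecioyl chloride)
Product: 18 (4S,5R,7R,8R,9S,10S)-8-[(tert-butyldimethylsilyl)oxy]-2-oxoeremophil-11-en-9-yl 3-methylbut-2-enoate
Conditions: 17 (3 equiv), pyridine, DMAP (0.2 equiv), CH2Cl2, 0 → 40 °C
Reagents that add atoms: none
Why: DMAP-catalysed acylation of the hindered axial alcohol through the acylpyridinium ion (nucleophilic catalysis), with pyridine as a weak base to suppress vinylketene formation and deconjugation of the senecioate; C9 keeps its configuration.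

**Step 10**
Reactants: 18 (4S,5R,7R,8R,9S,10S)-8-[(tert-butyldimethylsilyl)oxy]-2-oxoeremophil-11-en-9-yl 3-methylbut-2-enoate
Product: 19 (4S,5R,7R,8R,9S,10S)-8-acetoxy-2-oxoeremophil-11-en-9-yl 3-methylbut-2-enoate (target, CNP0150397.1)
Conditions: Ac2O (5 equiv), Cu(OTf)2 (5 mol %), CH2Cl2, 23 °C
Reagents that add atoms: acetic anhydride CC(=O)OC(C)=O
Why: Lewis-acid-catalysed direct exchange of a silyl ether for an acetate: the activated anhydride acylates the ether oxygen and the silyl group leaves as its acetate, with retention at C8 and without a free alkoxide that could trigger acyl migration from O-9.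

**Compound list**
1 | p-cresol (4-methylphenol) | Cc1ccc(O)cc1 | starting material
2 | allyltrimethylsilane | C=CC[Si](C)(C)C | starting material
3 | 4-methyl-4-(prop-2-en-1-yl)cyclohexa-2,5-dien-1-one | C=CCC1(C)C=CC(=O)C=C1 | intermediate
4 | 2-methylbut-2-ene | CC=C(C)C | starting material
5 | 4-methyl-4-(3-methylbut-2-en-1-yl)cyclohexa-2,5-dien-1-one | CC(C)=CCC1(C)C=CC(=O)C=C1 | intermediate
6 | ethyl glyoxylate | CCOC(=O)C=O | starting material
7 | ethyl (2R,3R)-2-hydroxy-4-methyl-3-[(1-methyl-4-oxocyclohexa-2,5-dien-1-yl)methyl]pent-4-enoate | C=C(C)[C@@H](CC1(C)C=CC(=O)C=C1)[C@@H](O)C(=O)OCC | intermediate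
8 | ethyl (2R,3R)-2-[(tert-butyldimethylsilyl)oxy]-4-methyl-3-[(1-methyl-4-oxocyclohexa-2,5-dien-1-yl)methyl]pent-4-enoate | C=C(C)[C@@H](CC1(C)C=CC(=O)C=C1)[C@@H](O[Si](C)(C)C(C)(C)C)C(=O)OCC | intermediate
9 | methylzinc dienolate of the C4-methylated ring (O–ZnMe on C2, otherwise as 10) | C=C(C)[C@@H](C[C@@]1(C)C=CC(O[Zn]C)=C[C@@H]1C)[C@@H](O[Si](C)(C)C(C)(C)C)C(=O)OCC | intermediate
10 | ethyl (2R,3R)-2-[(tert-butyldimethylsilyl)oxy]-3-{[(1S,6S)-1,6-dimethyl-4-[(trimethylsilyl)oxy]cyclohexa-2,4-dien-1-yl]methyl}-4-methylpent-4-enoate | C=C(C)[C@@H](C[C@@]1(C)C=CC(O[Si](C)(C)C)=C[C@@H]1C)[C@@H](O[Si](C)(C)C(C)(C)C)C(=O)OCC | intermediate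
11 | (2R,3R)-2-[(tert-butyldimethylsilyl)oxy]-3-{[(1S,6S)-1,6-dimethyl-4-[(trimethylsilyl)oxy]cyclohexa-2,4-dien-1-yl]methyl}-4-methylpent-4-enal | C=C(C)[C@@H](C[C@@]1(C)C=CC(O[Si](C)(C)C)=C[C@@H]1C)[C@@H](O[Si](C)(C)C(C)(C)C)C=O | intermediate
12 | (2R,3R)-2-[(tert-butyldimethylsilyl)oxy]-3-{[(1R,6S)-1,6-dimethyl-4-oxocyclohex-2-en-1-yl]methyl}-4-methylpent-4-enal | C=C(C)[C@@H](C[C@@]1(C)C=CC(=O)C[C@@H]1C)[C@@H](O[Si](C)(C)C(C)(C)C)C=O | intermediate
13 | (4S,5R,7R,8R,10S)-8-[(tert-butyldimethylsilyl)oxy]eremophil-11-ene-2,9-dione, cis-fused | C=C(C)[C@H]1C[C@@]2(C)[C@H](CC(=O)C[C@@H]2C)C(=O)[C@@H]1O[Si](C)(C)C(C)(C)C | intermediate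
14 | (4S,5R,7R,8R,10S)-8-[(tert-butyldimethylsilyl)oxy]-2,2-dimethoxyeremophil-11-en-9-one | C=C(C)[C@H]1C[C@@]2(C)[C@H](CC(OC)(OC)C[C@@H]2C)C(=O)[C@@H]1O[Si](C)(C)C(C)(C)C | intermediate
15 | (4S,5R,7R,8R,9S,10S)-8-[(tert-butyldimethylsilyl)oxy]-2,2-dimethoxyeremophil-11-en-9-ol | C=C(C)[C@H]1C[C@@]2(C)[C@H](CC(OC)(OC)C[C@@H]2C)[C@H](O)[C@@H]1O[Si](C)(C)C(C)(C)C | intermediate
16 | (4S,5R,7R,8R,9S,10S)-8-[(tert-butyldimethylsilyl)oxy]-9-hydroxyeremophil-11-en-2-one | C=C(C)[C@H]1C[C@@]2(C)[C@H](CC(=O)C[C@@H]2C)[C@H](O)[C@@H]1O[Si](C)(C)C(C)(C)C | intermediate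
17 | 3-methylbut-2-enoyl chloride (senecioyl chloride) | CC(C)=CC(=O)Cl | starting material
18 | (4S,5R,7R,8R,9S,10S)-8-[(tert-butyldimethylsilyl)oxy]-2-oxoeremophil-11-en-9-yl 3-methylbut-2-enoate | C=C(C)[C@H]1C[C@@]2(C)[C@H](CC(=O)C[C@@H]2C)[C@H](OC(=O)C=C(C)C)[C@@H]1O[Si](C)(C)C(C)(C)C | intermediate
19 | (4S,5R,7R,8R,9S,10S)-8-acetoxy-2-oxoeremophil-11-en-9-yl 3-methylbut-2-enoate | C=C(C)[C@H]1C[C@@]2(C)[C@H](CC(=O)C[C@@H]2C)[C@H](OC(=O)C=C(C)C)[C@@H]1OC(C)=O | target

**Totals and risks**
Total step count: 10. Longest linear sequence: 10 steps (from p-cresol).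

The three steps most likely to fail are steps 3, 5 and 7.

Step 3 (glyoxylate–ene). The anti sense with this trisubstituted alkene rests on a transition-state argument, not on direct precedent, and the Lewis acid may trigger allyl migration in the dienone. The fallback sets out from 5 and comes back at 7. The ene reaction is run with the mirror-image catalyst [Cu((S,S)-t-Bu-box)](SbF6)2, which, if the reaction is syn-selective, gives ethyl (2S,3R)-2-hydroxy-4-methyl-3-[(1-methyl-4-oxocyclohexa-2,5-dien-1-yl)methyl]pent-4-enoate F1 with the correct C7 and the wrong C8. Mitsunobu inversion (4-nitrobenzoic acid, PPh3, DIAD, THF) then gives the (2R,3R)-4-nitrobenzoate F2, and K2CO3 in EtOH removes the benzoate to give 7. C8 is thus set by SN2 inversion instead of by the catalyst.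

Step 5 (desymmetrising methylation). Methyl must enter anti to the C6 chain, and the discrimination between a methyl and a CH2R group on a flat dienone may be modest.

Step 7 (Stetter cyclisation). The aldehyde is α-branched and α-silyloxylated, so Breslow-intermediate formation may be slow and silyloxide loss or C8 epimerisation may compete; the acceptor carbon also sits next to a quaternary centre. The fallback sets out from 12 and comes back at 13. The same C9–C10 bond is made by single-electron umpolung: SmI2 (2.5 equiv), t-BuOH, THF, −78 °C turns the aldehyde into a ketyl radical anion that adds 6-exo to C10 from the tether face. This gives cis-fused (4S,5R,7R,8R,10S)-8-[(tert-butyldimethylsilyl)oxy]-9-hydroxyeremophil-11-en-2-one F3 as a C9 epimer mixture, which Dess–Martin periodinane oxidises to 13.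

**Further compounds**
F1 | step 3 | ethyl (2S,3R)-2-hydroxy-4-methyl-3-[(1-methyl-4-oxocyclohexa-2,5-dien-1-yl)methyl]pent-4-enoate | C=C(C)[C@@H](CC1(C)C=CC(=O)C=C1)[C@H](O)C(=O)OCC
F2 | step 3 | ethyl (2R,3R)-4-methyl-3-[(1-methyl-4-oxocyclohexa-2,5-dien-1-yl)methyl]-2-[(4-nitrobenzoyl)oxy]pent-4-enoate | C=C(C)[C@@H](CC1(C)C=CC(=O)C=C1)[C@@H](OC(=O)c2ccc(cc2)[N+](=O)[O-])C(=O)OCC
F3 | step 7 | (4S,5R,7R,8R,10S)-8-[(tert-butyldimethylsilyl)oxy]-9-hydroxyeremophil-11-en-2-one (C9 epimer mixture) | C=C(C)[C@H]1C[C@@]2(C)[C@H](CC(=O)C[C@@H]2C)C(O)[C@@H]1O[Si](C)(C)C(C)(C)C
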